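The tetrahydropyran (O1, C2 aryl-bearing, C4 acetoxy-bearing, C6 arylethyl-bearing) is cut between C4 and the C5 methylene. The unit O1–C6–C5 is read as an acetate ester on the benzylic C2 oxygen and C4 as an aldehyde carbon, so the ring is closed by a SmI2-promoted intramolecular Reformatsky aldol of a β-(bromoacetoxy) aldehyde. In one operation this forms the C4–C5 bond, closes the six-membered ring as a δ-lactone and, through a samarium chelate, sets the C4 oxygen trans to the C2 aryl group, the axial orientation of the target. The lactone carbonyl (C6) later takes up the arylethyl chain and an axial hydride.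

Key step: step 5

Remark: the target is read as (2S,4S,6S); the aryl group at C2 and the arylethyl group at C6 are cis (both equatorial) and the acetoxy group at C4 is trans to both (axial).

Step 1
Reactants: 1 3,4-dihydroxy-5-methoxybenzaldehyde
Product: 2 3,4-bis(benzyloxy)-5-methoxybenzaldehyde
Conditions: BnBr, K2CO3, DMF, 60 °C
Reagents that add atoms: benzyl bromide, BrCc1ccccc1
Why: Williamson etherification of both phenoxides gives benzyl ethers that should survive every later step and leave together by hydrogenolysis at the end.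

Step 2
Reactants: 2 3,4-bis(benzyloxy)-5-methoxybenzaldehyde
Product: 4 (S)-1-[3,4-bis(benzyloxy)-5-methoxyphenyl]but-3-en-1-ol, via borinic ester 3 (not isolated)
Conditions: (−)-Ipc2BOMe, allylMgBr, Et2O, 0 °C to rt; then 2, −78 °C; then NaOH, H2O2, 0 °C to rt
Reagents that add atoms: allylmagnesium bromide, C=CC[Mg]Br
Why: Brown asymmetric allylboration: the B-allyldiisopinocampheylborane made in the flask transfers its allyl group through a chair-like Zimmerman–Traxler transition state in which the isopinocampheyl groups derived from (+)-α-pinene direct attack to the Si face of the aryl aldehyde, setting the benzylic carbinol as S, and alkaline H2O2 then cleaves borinic ester 3.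

Step 3
Reactants: 4 (S)-1-[3,4-bis(benzyloxy)-5-methoxyphenyl]but-3-en-1-ol
Product: 5 (S)-1-[3,4-bis(benzyloxy)-5-methoxyphenyl]but-3-en-1-yl 2-bromoacetate
Conditions: BrCH2COBr, pyridine, CH2Cl2, −20 to 0 °C
Reagents that add atoms: bromoacetyl bromide, BrCC(Br)=O
Why: O-acylation with the acid bromide leaves the stereocenter untouched and installs the two carbons that become C5 and C6 together with the bromide needed for enolate generation.

Step 4
Reactants: 5 (S)-1-[3,4-bis(benzyloxy)-5-methoxyphenyl]but-3-en-1-yl 2-bromoacetate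
Product: 7 (S)-1-[3,4-bis(benzyloxy)-5-methoxyphenyl]-3-oxopropyl 2-bromoacetate, via ozonide 6 (not isolated)
Conditions: O3, CH2Cl2, −78 °C (Sudan red 7B end point); then Me2S, −78 °C to rt; used crude
Reagents that add atoms: ozone, [O-][O+]=O
Why: Criegee ozonolysis cleaves the only alkene through ozonide 6, the indicator dye stops ozone before the electron-rich arene is attacked, and the neutral reductive work-up without chromatography avoids β-elimination of the acyloxy group.

Step 5
Reactants: 7 (S)-1-[3,4-bis(benzyloxy)-5-methoxyphenyl]-3-oxopropyl 2-bromoacetate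
Product: 9 (4R,6S)-6-[3,4-bis(benzyloxy)-5-methoxyphenyl]-4-hydroxytetrahydro-2H-pyran-2-one, via samarium enolate 8 (not isolated)
Conditions: SmI2 (2.2 equiv), THF, −78 °C; then pH 7 buffer
Reagents that add atoms: none
Why: Two single-electron transfers from SmI2 cleave the C–Br bond and give the trivalent samarium enolate 8 of the acetate ester, which adds to the tethered aldehyde. The closest known reaction type is the SmI2-promoted intramolecular Reformatsky reaction of β-(bromoacetoxy) aldehydes, which gives β-hydroxy-δ-valerolactones with 1,3-asymmetric induction. The six-membered lactone ring closes in the 6-(enolendo)-exo-trig mode, the enolate carbon (future C5) attacking the aldehyde carbon (future C4). The new C4 stereocenter is controlled by the benzylic C2 center: samarium bridges the enolate oxygen and the aldehyde oxygen in a chair-like bicyclic transition state, so the aldehyde oxygen must be axial while the aryl group stays equatorial and away from the metal, and the hydroxyl should end trans to the aryl group (4R). The step needs chemoselectivity for the C–Br bond over the aldehyde carbonyl, secured by the much faster electron transfer to the α-bromo ester at −78 °C, and it needs ring closure to outrun β-elimination of the acyloxy group, secured by the cold, neutral and fast conditions and by the favourable six-membered chelate.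

Step 6
Reactants: 9 (4R,6S)-6-[3,4-bis(benzyloxy)-5-methoxyphenyl]-4-hydroxytetrahydro-2H-pyran-2-one
Product: 10 (4R,6S)-6-[3,4-bis(benzyloxy)-5-methoxyphenyl]-4-[(tert-butyldimethylsilyl)oxy]tetrahydro-2H-pyran-2-one
Conditions: TBSCl, imidazole, DMF, rt
Reagents that add atoms: tert-butyldimethylsilyl chloride, CC(C)(C)[Si](C)(C)Cl
Why: Imidazole-mediated silylation is mild enough not to trigger β-elimination of the β-hydroxy lactone and masks the hydroxyl against the Grignard reagent of step 9.

Step 7
Reactants: 11 4-(2-hydroxyethyl)-2-methoxyphenol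
Product: 12 2-[4-(benzyloxy)-3-methoxyphenyl]ethanol
Conditions: BnBr, K2CO3, acetone, reflux
Reagents that add atoms: benzyl bromide, BrCc1ccccc1
Why: Williamson etherification is chemoselective for the phenol because K2CO3 forms only the phenoxide while the primary alcohol stays protonated.

Step 8
Reactants: 12 2-[4-(benzyloxy)-3-methoxyphenyl]ethanol
Product: 13 1-(benzyloxy)-4-(2-bromoethyl)-2-methoxybenzene
Conditions: CBr4, PPh3, CH2Cl2, 0 °C
Reagents that add atoms: carbon tetrabromide, BrC(Br)(Br)Br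
Why: Appel reaction, in which bromide displaces the alkoxyphosphonium group in an SN2 step at the primary carbon.

Step 9
Reactants: 10 (4R,6S)-6-[3,4-bis(benzyloxy)-5-methoxyphenyl]-4-[(tert-butyldimethylsilyl)oxy]tetrahydro-2H-pyran-2-one; 13 1-(benzyloxy)-4-(2-bromoethyl)-2-methoxybenzene
Product: 15 (4R,6S)-6-[3,4-bis(benzyloxy)-5-methoxyphenyl]-2-{2-[4-(benzyloxy)-3-methoxyphenyl]ethyl}-4-[(tert-butyldimethylsilyl)oxy]tetrahydro-2H-pyran-2-ol (lactol), via Grignard reagent 14 (not isolated)
Conditions: 13, Mg, THF, rt; then 10, THF, −78 °C; sat. aq. NH4Cl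
Reagents that add atoms: none
Why: Grignard addition to a δ-lactone should stop after one addition because the tetrahedral magnesium hemiketal alkoxide persists at −78 °C, so the quench gives the lactol (in equilibrium with its open hydroxy ketone) without involving the two existing stereocenters.

Step 10
Reactants: 15 (4R,6S)-6-[3,4-bis(benzyloxy)-5-methoxyphenyl]-2-{2-[4-(benzyloxy)-3-methoxyphenyl]ethyl}-4-[(tert-butyldimethylsilyl)oxy]tetrahydro-2H-pyran-2-ol
Product: 17 (2S,4S,6S)-2-[3,4-bis(benzyloxy)-5-methoxyphenyl]-6-{2-[4-(benzyloxy)-3-methoxyphenyl]ethyl}-4-[(tert-butyldimethylsilyl)oxy]tetrahydro-2H-pyran, via oxocarbenium ion 16 (not isolated)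
Conditions: Et3SiH, BF3·OEt2 (promoter), CH2Cl2–MeCN, −78 to −40 °C; aq. NaHCO3
Reagents that add atoms: none
Why: Lewis-acid ionisation of the hemiketal gives cyclic oxocarbenium ion 16, which Et3SiH reduces (ionic hydrogenation of a lactol) by hydride delivery along the axial trajectory of the half-chair that keeps the C2 aryl group pseudo-equatorial, so the arylethyl chain should end equatorial and C6 is set as S, cis to C2.

Step 11
Reactants: 17 (2S,4S,6S)-2-[3,4-bis(benzyloxy)-5-methoxyphenyl]-6-{2-[4-(benzyloxy)-3-methoxyphenyl]ethyl}-4-[(tert-butyldimethylsilyl)oxy]tetrahydro-2H-pyran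
Product: 18 (2S,4S,6S)-2-[3,4-bis(benzyloxy)-5-methoxyphenyl]-6-{2-[4-(benzyloxy)-3-methoxyphenyl]ethyl}tetrahydro-2H-pyran-4-ol
Conditions: TBAF, THF, 0 °C to rt
Reagents that add atoms: none
Why: Fluoride-driven desilylation frees the axial alcohol and leaves the benzyl ethers and the ring untouched.

Step 12
Reactants: 18 (2S,4S,6S)-2-[3,4-bis(benzyloxy)-5-methoxyphenyl]-6-{2-[4-(benzyloxy)-3-methoxyphenyl]ethyl}tetrahydro-2H-pyran-4-ol
Product: 19 (2S,4S,6S)-2-[3,4-bis(benzyloxy)-5-methoxyphenyl]-6-{2-[4-(benzyloxy)-3-methoxyphenyl]ethyl}tetrahydro-2H-pyran-4-yl acetate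
Conditions: Ac2O, pyridine, DMAP (cat.), CH2Cl2, rt
Reagents that add atoms: acetic anhydride, CC(=O)OC(C)=O
Why: DMAP-catalysed O-acylation of the secondary alcohol proceeds with retention at C4.

Step 13
Reactants: 19 (2S,4S,6S)-2-[3,4-bis(benzyloxy)-5-methoxyphenyl]-6-{2-[4-(benzyloxy)-3-methoxyphenyl]ethyl}tetrahydro-2H-pyran-4-yl acetate
Product: 20 (2S,4S,6S)-2-(3,4-dihydroxy-5-methoxyphenyl)-6-[2-(4-hydroxy-3-methoxyphenyl)ethyl]tetrahydro-2H-pyran-4-yl acetate
Conditions: H2 (1 atm), Pd/C, EtOAc, rt
Reagents that add atoms: none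
Why: Catalytic hydrogenolysis should remove the three aryl O-benzyl groups much faster than it attacks the ring benzylic C2–O bond of the dialkyl ether, and the acetate is inert, so stopping after uptake of three equivalents of H2 releases the three phenols.

Compound list
1 | 3,4-dihydroxy-5-methoxybenzaldehyde (5-hydroxyvanillin) | COc1cc(C=O)cc(O)c1O | starting material
2 | 3,4-bis(benzyloxy)-5-methoxybenzaldehyde | COc1cc(C=O)cc(OCc2ccccc2)c1OCc1ccccc1 | intermediate
3 | (S)-1-[3,4-bis(benzyloxy)-5-methoxyphenyl]but-3-en-1-yl diisopinocampheylborinate (isopinocampheyl groups from (+)-α-pinene) | C=CC[C@@H](c1cc(OCc2ccccc2)c(OCc2ccccc2)c(OC)c1)OB([C@@H]1C[C@@H]2C[C@H]([C@H]1C)C2(C)C)[C@@H]1C[C@@H]2C[C@H]([C@H]1C)C2(C)C | intermediate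
4 | (S)-1-[3,4-bis(benzyloxy)-5-methoxyphenyl]but-3-en-1-ol | C=CC[C@@H](c1cc(OCc2ccccc2)c(OCc2ccccc2)c(OC)c1)O | intermediate
5 | (S)-1-[3,4-bis(benzyloxy)-5-methoxyphenyl]but-3-en-1-yl 2-bromoacetate | C=CC[C@@H](c1cc(OCc2ccccc2)c(OCc2ccccc2)c(OC)c1)OC(=O)CBr | intermediate
6 | (1S)-1-[3,4-bis(benzyloxy)-5-methoxyphenyl]-2-(1,2,4-trioxolan-3-yl)ethyl 2-bromoacetate (ozonide, trioxolane carbon unassigned) | O1OC(OC1)C[C@@H](c1cc(OCc2ccccc2)c(OCc2ccccc2)c(OC)c1)OC(=O)CBr | intermediate
7 | (S)-1-[3,4-bis(benzyloxy)-5-methoxyphenyl]-3-oxopropyl 2-bromoacetate | O=CC[C@@H](c1cc(OCc2ccccc2)c(OCc2ccccc2)c(OC)c1)OC(=O)CBr | intermediate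
8 | diiodosamarium O-enolate of the acetate ester of (S)-3-[3,4-bis(benzyloxy)-5-methoxyphenyl]-3-hydroxypropanal (trivalent samarium) | O=CC[C@@H](c1cc(OCc2ccccc2)c(OCc2ccccc2)c(OC)c1)OC(=C)O[Sm](I)I | intermediate
9 | (4R,6S)-6-[3,4-bis(benzyloxy)-5-methoxyphenyl]-4-hydroxytetrahydro-2H-pyran-2-one (hydroxyl trans to aryl) | O=C1C[C@H](O)C[C@@H](c2cc(OCc3ccccc3)c(OCc3ccccc3)c(OC)c2)O1 | intermediate
10 | (4R,6S)-6-[3,4-bis(benzyloxy)-5-methoxyphenyl]-4-[(tert-butyldimethylsilyl)oxy]tetrahydro-2H-pyran-2-one | O=C1C[C@H](O[Si](C)(C)C(C)(C)C)C[C@@H](c2cc(OCc3ccccc3)c(OCc3ccccc3)c(OC)c2)O1 | intermediate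
11 | 4-(2-hydroxyethyl)-2-methoxyphenol (homovanillyl alcohol) | COc1cc(CCO)ccc1O | starting material
12 | 2-[4-(benzyloxy)-3-methoxyphenyl]ethanol | COc1cc(CCO)ccc1OCc1ccccc1 | intermediate
13 | 1-(benzyloxy)-4-(2-bromoethyl)-2-methoxybenzene | COc1cc(CCBr)ccc1OCc1ccccc1 | intermediate
14 | {2-[4-(benzyloxy)-3-methoxyphenyl]ethyl}magnesium bromide | COc1cc(CC[Mg]Br)ccc1OCc1ccccc1 | intermediate
15 | (4R,6S)-6-[3,4-bis(benzyloxy)-5-methoxyphenyl]-2-{2-[4-(benzyloxy)-3-methoxyphenyl]ethyl}-4-[(tert-butyldimethylsilyl)oxy]tetrahydro-2H-pyran-2-ol (lactol, both C2 anomers, in equilibrium with the open hydroxy ketone) | COc1cc(CCC2(O)C[C@H](O[Si](C)(C)C(C)(C)C)C[C@@H](c3cc(OCc4ccccc4)c(OCc4ccccc4)c(OC)c3)O2)ccc1OCc1ccccc1 | intermediate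
16 | cyclic oxocarbenium ion formed from 15 by loss of the C2 hydroxyl (C=O+ between the arylethyl-bearing carbon and the ring oxygen) | COc1cc(CCC=2C[C@H](O[Si](C)(C)C(C)(C)C)C[C@@H](c3cc(OCc4ccccc4)c(OCc4ccccc4)c(OC)c3)[O+]=2)ccc1OCc1ccccc1 | intermediate
17 | (2S,4S,6S)-2-[3,4-bis(benzyloxy)-5-methoxyphenyl]-6-{2-[4-(benzyloxy)-3-methoxyphenyl]ethyl}-4-[(tert-butyldimethylsilyl)oxy]tetrahydro-2H-pyran | COc1cc(CC[C@H]2C[C@H](O[Si](C)(C)C(C)(C)C)C[C@@H](c3cc(OCc4ccccc4)c(OCc4ccccc4)c(OC)c3)O2)ccc1OCc1ccccc1 | intermediate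
18 | (2S,4S,6S)-2-[3,4-bis(benzyloxy)-5-methoxyphenyl]-6-{2-[4-(benzyloxy)-3-methoxyphenyl]ethyl}tetrahydro-2H-pyran-4-ol | COc1cc(CC[C@H]2C[C@H](O)C[C@@H](c3cc(OCc4ccccc4)c(OCc4ccccc4)c(OC)c3)O2)ccc1OCc1ccccc1 | intermediate
19 | (2S,4S,6S)-2-[3,4-bis(benzyloxy)-5-methoxyphenyl]-6-{2-[4-(benzyloxy)-3-methoxyphenyl]ethyl}tetrahydro-2H-pyran-4-yl acetate | COc1cc(CC[C@H]2C[C@H](OC(C)=O)C[C@@H](c3cc(OCc4ccccc4)c(OCc4ccccc4)c(OC)c3)O2)ccc1OCc1ccccc1 | intermediate
20 | (2S,4S,6S)-2-(3,4-dihydroxy-5-methoxyphenyl)-6-[2-(4-hydroxy-3-methoxyphenyl)ethyl]tetrahydro-2H-pyran-4-yl acetate | COc1cc(CC[C@H]2C[C@H](OC(C)=O)C[C@@H](c3cc(O)c(O)c(OC)c3)O2)ccc1O | target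

Total step count: 13. Longest linear sequence: 11 steps (steps 1–6 and 9–13); steps 7 and 8 prepare the side-chain bromide.

Steps most likely to fail

Step 5 (key ring closure). The bromoacetoxy group may be lost by β-elimination from the aldehyde or from the samarium aldolate, the aldehyde may be reduced or pinacol-coupled, and the 1,3-induction may erode if the chelate is not maintained. The fallback sets out from alcohol 4. Acylation with acryloyl chloride and Et3N would give the acrylate ester F1. Ring-closing metathesis with the second-generation Grubbs catalyst in refluxing CH2Cl2 would close the same C4–C5 bond as a double bond and give the dihydropyranone F2. Nucleophilic epoxidation with H2O2 and NaOH in MeOH should occur anti to the aryl group and give the epoxy lactone F3. Reductive opening at the α-carbon with (PhSe)2, NaBH4 and AcOH in EtOH would then give the trans hydroxy lactone, and the route is rejoined at 9.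

Step 4 (oxidative cleavage). Ozone may over-oxidise the electron-rich trioxygenated arene or the benzyl ethers, bromoacetic acid may be eliminated from the β-acyloxy aldehyde during work-up, and dimethyl sulfide may be alkylated by the bromoacetate. The fallback sets out from 5. Dihydroxylation with catalytic OsO4 and N-methylmorpholine N-oxide in acetone–water would give the diol F4 as a pair of carbinol epimers. Glycol cleavage with NaIO4 on silica gel in CH2Cl2 at rt, neutral and free of ozone, would give the aldehyde, and the route is rejoined at 7.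

Step 10 (oxocarbenium reduction). Hydride delivery may lose facial selectivity because the axial silyloxy group at C4 lies syn to the axial trajectory at C6, and the Lewis acid may remove the silyl group or ionise the benzylic C2–O bond. The fallback sets out from lactol 15. TBAF would give the β-hydroxy ketone F5 (in equilibrium with its lactol). Narasaka–Prasad reduction (excess Et2BOMe, NaBH4, THF–MeOH, −78 °C) should deliver hydride to the boron chelate and set the C6 carbinol syn to the C4 hydroxyl, giving the syn,syn-triol F6. Catalytic p-toluenesulfonic acid in CH2Cl2 should ionise only the electron-rich benzylic C2–OH. The C6 hydroxyl would then close the ring reversibly, so the thermodynamically preferred 2,6-cis ether with the C4 hydroxyl axial should result, and the route is rejoined at 18.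

Further compounds
F1 | step 5 | (S)-1-[3,4-bis(benzyloxy)-5-methoxyphenyl]but-3-en-1-yl acrylate | C=CC[C@@H](c1cc(OCc2ccccc2)c(OCc2ccccc2)c(OC)c1)OC(=O)C=C
F2 | step 5 | (S)-6-[3,4-bis(benzyloxy)-5-methoxyphenyl]-5,6-dihydro-2H-pyran-2-one | O=C1C=CC[C@@H](c2cc(OCc3ccccc3)c(OCc3ccccc3)c(OC)c2)O1
F3 | step 5 | (1R,4S,6R)-4-[3,4-bis(benzyloxy)-5-methoxyphenyl]-3,7-dioxabicyclo[4.1.0]heptan-2-one (epoxide oxygen trans to the aryl group) | O=C1[C@@H]2O[C@@H]2C[C@@H](c3cc(OCc4ccccc4)c(OCc4ccccc4)c(OC)c3)O1
F4 | step 4 | (1S)-1-[3,4-bis(benzyloxy)-5-methoxyphenyl]-3,4-dihydroxybutyl 2-bromoacetate (both C3 epimers) | OCC(O)C[C@@H](c1cc(OCc2ccccc2)c(OCc2ccccc2)c(OC)c1)OC(=O)CBr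
F5 | step 10 | (1S,3R)-1-[3,4-bis(benzyloxy)-5-methoxyphenyl]-7-[4-(benzyloxy)-3-methoxyphenyl]-1,3-dihydroxyheptan-5-one | COc1cc(CCC(=O)C[C@H](O)C[C@@H](c2cc(OCc3ccccc3)c(OCc3ccccc3)c(OC)c2)O)ccc1OCc1ccccc1
F6 | step 10 | (1S,3S,5S)-1-[3,4-bis(benzyloxy)-5-methoxyphenyl]-7-[4-(benzyloxy)-3-methoxyphenyl]heptane-1,3,5-triol | COc1cc(CC[C@H](O)C[C@H](O)C[C@@H](c2cc(OCc3ccccc3)c(OCc3ccccc3)c(OC)c2)O)ccc1OCc1ccccc1
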